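**Strategy.** Everything rests on cutting the C3–C4 bond of ring C. The key step exploits the ortho relationship on ring A between O1 and the C4 carbonyl carbon. C4 is carried as a methyl ester carbon and C3 as the inner carbon of a vinyl group on the C2 ether carbon, so the O1–C2 bond and the (S) centre exist before ring closure. A titanium alkylidene then joins C3 to C4 by carbonyl–olefin metathesis and closes ring C as a 4-methoxy-2H-chromene, a masked C4 ketone, in one operation. The precursor is a methyl benzoate with the 8-prenyl group, two MOM ethers and, on the future O1, the (S)-1-(2,2-dimethylchroman-6-yl)allyl group.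

Key step: step 12

Assumption on the chemistry: with L = (Sa,Sc,Sc)-O,O'-(1,1'-binaphthalene-2,2'-diyl) N,N-bis(1-phenylethyl)phosphoramidite, the iridium catalyst is taken to give the (S) 1-arylallyl ether; if a first run shows the opposite sense, the (Ra,Rc,Rc) ligand is used with nothing else changed.

Structure remark: the CIP order O > aryl > C3 > H is the same in the allyl ether, the chromene and the flavanone, so the (1S) ether maps onto the (2S) target without a change of descriptor.

**Step 1**
Reactants: 1 methyl 2,4,6-trihydroxybenzoate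
Product: 2 methyl 2-hydroxy-4,6-bis(methoxymethoxy)benzoate
Conditions: MOMCl (2.2 equiv), i-Pr2NEt, CH2Cl2, 0 °C → rt
Reagents that add atoms: chloromethyl methyl ether, COCCl
Why: Phenol O-alkylation (MOM acetal formation) should take the para hydroxyl and one ortho hydroxyl, while the remaining ortho hydroxyl is held in a hydrogen bond to the ester carbonyl and stays free, as is usual for 2,4,6-trihydroxyaryl carbonyl compounds.

**Step 2**
Reactants: 2 methyl 2-hydroxy-4,6-bis(methoxymethoxy)benzoate; 3 allyl bromide
Product: 4 methyl 2-(allyloxy)-4,6-bis(methoxymethoxy)benzoate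
Conditions: K2CO3, DMF, 50 °C
Reagents that add atoms: allyl bromide 3, C=CCBr
Why: Williamson ether synthesis, in which carbonate in a polar aprotic solvent breaks the hydrogen bond and the unhindered allylic bromide alkylates the phenoxide on oxygen.

**Step 3**
Reactants: 4 methyl 2-(allyloxy)-4,6-bis(methoxymethoxy)benzoate
Product: 6 methyl 3-allyl-2-hydroxy-4,6-bis(methoxymethoxy)benzoate, via ortho-allyl cyclohexadienone 5 (not isolated)
Conditions: PhNEt2, 190 °C
Reagents that add atoms: none
Why: Aromatic Claisen rearrangement moves the allyl group to the only ortho carbon that bears hydrogen, and tautomerisation of dienone 5 returns the phenol on the oxygen next to the new side chain, which fixes the regiochemistry of the later prenyl group without ambiguity.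

**Step 4**
Reactants: 6 methyl 3-allyl-2-hydroxy-4,6-bis(methoxymethoxy)benzoate; 7 2-methylbut-2-ene
Product: 8 methyl 2-hydroxy-4,6-bis(methoxymethoxy)-3-(3-methylbut-2-enyl)benzoate
Conditions: 2-methylbut-2-ene (excess), (H2IMes)(PCy3)Cl2Ru=CHPh (second-generation Grubbs catalyst, 3 mol%), CH2Cl2, 40 °C
Reagents that add atoms: 2-methylbut-2-ene 7, CC=C(C)C
Why: Olefin cross-metathesis of the terminal allyl group with excess 2-methylbut-2-ene should give the prenyl group, since the trisubstituted product olefin does not re-enter the cycle and the phenol, ester and acetals are tolerated.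

**Step 5**
Reactants: 9 4-hydroxybenzaldehyde; 10 3-chloro-3-methylbut-1-yne
Product: 11 4-[(2-methylbut-3-yn-2-yl)oxy]benzaldehyde
Conditions: DBU, CuCl2 (cat.), MeCN, 0 °C
Reagents that add atoms: 3-chloro-3-methylbut-1-yne 10, CC(C)(Cl)C#C
Why: Copper-catalysed propargylic substitution, in which the copper acetylide of the tertiary chloride ionises easily and the phenoxide of this acidic phenol adds at the tertiary carbon to give the aryl 1,1-dimethylpropargyl ether.

**Step 6**
Reactants: 11 4-[(2-methylbut-3-yn-2-yl)oxy]benzaldehyde
Product: 15 2,2-dimethyl-2H-chromene-6-carbaldehyde, via allenyl cyclohexadienone 12 (not isolated), via ortho-allenylphenol 13 (not isolated), via ortho-quinone methide 14 (not isolated)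
Conditions: PhNEt2, 190 °C
Reagents that add atoms: none
Why: Propargyl Claisen rearrangement to either of the two equivalent ortho carbons, tautomerisation, a 1,5-hydrogen shift and oxa-6π electrocyclisation form the 2,2-dimethylchromene in one heating operation.

**Step 7**
Reactants: 15 2,2-dimethyl-2H-chromene-6-carbaldehyde
Product: 16 2,2-dimethylchroman-6-carbaldehyde
Conditions: H2 (1 atm), Pd/C, Ph2S (cat.), EtOAc, rt
Reagents that add atoms: none
Why: Heterogeneous catalytic hydrogenation saturates the cis-disubstituted styrenyl olefin, and the sulfide-moderated palladium surface should leave the electron-rich aromatic aldehyde unreduced.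

**Step 8**
Reactants: 16 2,2-dimethylchroman-6-carbaldehyde; 17 triethyl phosphonoacetate
Product: 18 ethyl (E)-3-(2,2-dimethylchroman-6-yl)prop-2-enoate
Conditions: NaH, THF, 0 °C → rt
Reagents that add atoms: triethyl phosphonoacetate 17, CCOC(=O)CP(=O)(OCC)OCC
Why: Horner–Wadsworth–Emmons olefination with a stabilised phosphonate anion should give the (E)-cinnamate under thermodynamic control of the oxaphosphetane.

**Step 9**
Reactants: 18 ethyl (E)-3-(2,2-dimethylchroman-6-yl)prop-2-enoate
Product: 19 (E)-3-(2,2-dimethylchroman-6-yl)prop-2-en-1-ol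
Conditions: i-Bu2AlH (2.5 equiv), CH2Cl2, −78 °C; aq. KNaC4H4O6
Reagents that add atoms: none
Why: 1,2-Reduction of the unsaturated ester by an electrophilic aluminium hydride at low temperature should give the allylic alcohol without conjugate reduction or loss of the (E) geometry.

**Step 10**
Reactants: 19 (E)-3-(2,2-dimethylchroman-6-yl)prop-2-en-1-ol
Product: 20 (E)-3-(2,2-dimethylchroman-6-yl)prop-2-enyl methyl carbonate
Conditions: ClCO2Me, pyridine, CH2Cl2, 0 °C
Reagents that add atoms: methyl chloroformate, COC(=O)Cl
Why: Acylation of the primary allylic alcohol with a chloroformate under pyridine buffering installs the carbonate leaving group without ionising the electron-rich cinnamyl system.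

**Step 11**
Reactants: 8 methyl 2-hydroxy-4,6-bis(methoxymethoxy)-3-(3-methylbut-2-enyl)benzoate; 20 (E)-3-(2,2-dimethylchroman-6-yl)prop-2-enyl methyl carbonate
Product: 22 methyl 2-[(1S)-1-(2,2-dimethylchroman-6-yl)prop-2-enoxy]-4,6-bis(methoxymethoxy)-3-(3-methylbut-2-enyl)benzoate, via lithium aryloxide 21 (not isolated)
Conditions: 8 (1.3 equiv), LiN(SiMe3)2, THF, 0 °C; then 20, [Ir(cod)Cl]2 (2 mol%), (Sa,Sc,Sc)-L (4 mol%, activated with n-PrNH2), THF, 25 → 50 °C
Reagents that add atoms: none
Why: Iridium-catalysed asymmetric allylic etherification, in which the cyclometallated iridium phosphoramidite complex ionises the linear carbonate to an allyl complex and the aryloxide attacks the aryl-bearing terminus anti to the metal, so that the branched ether forms and the ligand configuration fixes the face of attack and thereby the (S) centre.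

**Step 12**
Reactants: 22 methyl 2-[(1S)-1-(2,2-dimethylchroman-6-yl)prop-2-enoxy]-4,6-bis(methoxymethoxy)-3-(3-methylbut-2-enyl)benzoate
Product: 24 (2S)-2-(2,2-dimethylchroman-6-yl)-4-methoxy-5,7-bis(methoxymethoxy)-8-(3-methylbut-2-enyl)-2H-chromene, via C3 titanium alkylidene 23 (not isolated)
Conditions: TiCl4, TMEDA, Zn, PbCl2 (cat.), CH3CHBr2, THF–CH2Cl2, 0 → 65 °C; aq. K2CO3, basic Al2O3
Reagents that add atoms: none
Why: The ethylidene titanium reagent formed from TiCl4, Zn and CH3CHBr2 exchanges by (2+2) addition and cycloreversion with the monosubstituted vinyl group, releasing propene and placing titanium on C3 (23); this alkylidene adds across the neighbouring ester C=O to an oxatitanacyclobutane, which cycloreverts to the C3=C4 enol ether and a titanium oxo species (should the ester be ethylidenated first, ring-closing enol ether–olefin metathesis on titanium leads to the same product). The closest known reaction type is the olefinic ester cyclisation with reduced titanium alkylidenes of the Takai–Utimoto type, a carbonyl–olefin metathesis that makes cyclic enol ethers. Ring C, the only ring formed, closes in a 6-exo-trig sense: C3 attacks the ester carbon C4, whose carbonyl oxygen lies outside the ring and is lost to titanium, while O1, C2, C8a and C4a are already in place. No stereocentre is created, and C2 from step 11 should be neither deprotonated nor ionised under the aprotic, amine-buffered conditions. The step needs chemoselectivity for the vinyl group and the ester over the prenyl olefin and the MOM acetals; titanium alkylidenes engage only unhindered terminal olefins and carbonyl groups, the trisubstituted prenyl olefin is inert, and intramolecular delivery through a six-membered arrangement should offset the shielding of the benzoate by its two ortho substituents.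

**Step 13**
Reactants: 24 (2S)-2-(2,2-dimethylchroman-6-yl)-4-methoxy-5,7-bis(methoxymethoxy)-8-(3-methylbut-2-enyl)-2H-chromene
Product: 27 euchrenone a16 [(2S)-2-(2,2-dimethylchroman-6-yl)-5,7-dihydroxy-8-(3-methylbut-2-enyl)chroman-4-one], via bis-MOM flavanone 25 (not isolated), via 7-O-MOM flavanone 26 (not isolated)
Conditions: 3 M aq. HCl, THF, 45 °C
Reagents that add atoms: water, O
Why: Acid-catalysed enol ether hydrolysis (protonation at C3, hydration at C4, loss of methanol) unveils the C4 ketone, and the same dilute acid hydrolyses both MOM acetals; C2 takes no part, so its configuration should be retained.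

**Compound list**

1 | methyl 2,4,6-trihydroxybenzoate | COC(=O)c1c(O)cc(O)cc1O | starting material
2 | methyl 2-hydroxy-4,6-bis(methoxymethoxy)benzoate | COCOc1cc(O)c(C(=O)OC)c(OCOC)c1 | intermediate
3 | allyl bromide | C=CCBr | starting material
4 | methyl 2-(allyloxy)-4,6-bis(methoxymethoxy)benzoate | C=CCOc1cc(OCOC)cc(OCOC)c1C(=O)OC | intermediate
5 | methyl 5-allyl-2,4-bis(methoxymethoxy)-6-oxocyclohexa-1,3-diene-1-carboxylate (ortho-allyl cyclohexadienone) | C=CCC1C(=O)C(C(=O)OC)=C(OCOC)C=C1OCOC | intermediate (not isolated)
6 | methyl 3-allyl-2-hydroxy-4,6-bis(methoxymethoxy)benzoate | C=CCc1c(O)c(C(=O)OC)c(OCOC)cc1OCOC | intermediate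
7 | 2-methylbut-2-ene | CC=C(C)C | starting material
8 | methyl 2-hydroxy-4,6-bis(methoxymethoxy)-3-(3-methylbut-2-enyl)benzoate | CC(C)=CCc1c(O)c(C(=O)OC)c(OCOC)cc1OCOC | intermediate
9 | 4-hydroxybenzaldehyde | O=Cc1ccc(O)cc1 | starting material
10 | 3-chloro-3-methylbut-1-yne | CC(C)(Cl)C#C | starting material
11 | 4-[(2-methylbut-3-yn-2-yl)oxy]benzaldehyde | C#CC(C)(C)Oc1ccc(C=O)cc1 | intermediate
12 | 3-(3-methylbuta-1,2-dienyl)-4-oxocyclohexa-1,5-diene-1-carbaldehyde (allenyl cyclohexadienone) | O=CC1=CC(C=C=C(C)C)C(=O)C=C1 | intermediate (not isolated)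
13 | 4-hydroxy-3-(3-methylbuta-1,2-dienyl)benzaldehyde (ortho-allenylphenol) | CC(C)=C=Cc1cc(C=O)ccc1O | intermediate (not isolated)
14 | 3-(3-methylbut-2-enylidene)-4-oxocyclohexa-1,5-diene-1-carbaldehyde (ortho-quinone methide) | CC(C)=CC=C1C=C(C=O)C=CC1=O | intermediate (not isolated)
15 | 2,2-dimethyl-2H-chromene-6-carbaldehyde | CC1(C)C=Cc2cc(C=O)ccc2O1 | intermediate
16 | 2,2-dimethylchroman-6-carbaldehyde | CC1(C)CCc2cc(C=O)ccc2O1 | intermediate
17 | triethyl phosphonoacetate | CCOC(=O)CP(=O)(OCC)OCC | starting material
18 | ethyl (E)-3-(2,2-dimethylchroman-6-yl)prop-2-enoate | CCOC(=O)/C=C/c1ccc2OC(C)(C)CCc2c1 | intermediate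
19 | (E)-3-(2,2-dimethylchroman-6-yl)prop-2-en-1-ol | OC/C=C/c1ccc2OC(C)(C)CCc2c1 | intermediate
20 | (E)-3-(2,2-dimethylchroman-6-yl)prop-2-enyl methyl carbonate | COC(=O)OC/C=C/c1ccc2OC(C)(C)CCc2c1 | intermediate
21 | lithium 2-(methoxycarbonyl)-3,5-bis(methoxymethoxy)-6-(3-methylbut-2-enyl)phenoxide | [Li+].[O-]c1c(CC=C(C)C)c(OCOC)cc(OCOC)c1C(=O)OC | intermediate (not isolated)
22 | methyl 2-[(1S)-1-(2,2-dimethylchroman-6-yl)prop-2-enoxy]-4,6-bis(methoxymethoxy)-3-(3-methylbut-2-enyl)benzoate | CC(C)=CCc1c(OCOC)cc(OCOC)c(C(=O)OC)c1O[C@H](c1ccc2c(c1)CCC(C)(C)O2)C=C | intermediate (precursor of the key step)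
23 | titanium alkylidene at C3 of 22, written as the dichlorotitanium alkylidene, ether carbon unchanged | CC(C)=CCc1c(OCOC)cc(OCOC)c(C(=O)OC)c1O[C@H](c1ccc2c(c1)CCC(C)(C)O2)C=[Ti](Cl)Cl | intermediate (not isolated)
24 | (2S)-2-(2,2-dimethylchroman-6-yl)-4-methoxy-5,7-bis(methoxymethoxy)-8-(3-methylbut-2-enyl)-2H-chromene | CC(C)=CCc1c(OCOC)cc(OCOC)c2c1O[C@H](c1ccc3c(c1)CCC(C)(C)O3)C=C2OC | intermediate (product of the key step)
25 | (2S)-2-(2,2-dimethylchroman-6-yl)-5,7-bis(methoxymethoxy)-8-(3-methylbut-2-enyl)chroman-4-one | CC(C)=CCc1c(OCOC)cc(OCOC)c2c1O[C@H](c1ccc3c(c1)CCC(C)(C)O3)CC2=O | intermediate (not isolated)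
26 | (2S)-2-(2,2-dimethylchroman-6-yl)-5-hydroxy-7-(methoxymethoxy)-8-(3-methylbut-2-enyl)chroman-4-one | CC(C)=CCc1c(OCOC)cc(O)c2c1O[C@H](c1ccc3c(c1)CCC(C)(C)O3)CC2=O | intermediate (not isolated)
27 | euchrenone a16, (2S)-2-(2,2-dimethylchroman-6-yl)-5,7-dihydroxy-8-(3-methylbut-2-enyl)chroman-4-one | CC(C)=CCc1c(O)cc(O)c2c1O[C@H](c1ccc3c(c1)CCC(C)(C)O3)CC2=O | target

**Step count**

Total: 13 steps. Longest linear sequence: 9 steps (steps 5 to 13, from 4-hydroxybenzaldehyde 9); the ring A branch (steps 1 to 4) joins at step 11.

**Steps most likely to fail**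

1. Step 12. The doubly ortho-substituted benzoate may be slow to engage, so that the reaction stalls at an acyclic enol ether. Titanium bound at C3 next to the allylic aryl ether may expel the aryloxide by β-elimination. Zinc or titanium halides may ionise the C2–O bond and erode the configuration. The fallback sets out from 22 and comes back at 24, and it separates the two events and moves the ring closure to a metal that tolerates allylic ethers. Methylenation of the ester with Cp2TiMe2 (toluene, 65 °C, dark), free of halide Lewis acids, should give the 1-methoxyvinyl arene 6-[(1S)-1-[2-(1-methoxyethenyl)-3,5-bis(methoxymethoxy)-6-(3-methylbut-2-enyl)phenoxy]prop-2-enyl]-2,2-dimethylchroman F1. Ring-closing metathesis of F1 with Mo(=CHCMe2Ph)(=N-2,6-i-Pr2C6H3)[OCMe(CF3)2]2 (benzene, rt → 50 °C) should then join the vinyl group to the enol ether carbon and give 24. The six-membered closure should be kinetically preferred over the seven-membered closure onto the prenyl olefin.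

2. Step 11. The aryloxide, flanked by the ester and the prenyl group and chelated to lithium, may attack the allyl iridium complex slowly. The electron-rich branched ether may meanwhile re-ionise, leading to the linear ether and loss of enantiomeric purity. The fallback sets out from 20 (with 21 from 8) and comes back at 22, and it moves the asymmetric step to a small oxygen nucleophile and makes the hindered C–O bond stereospecifically. Iridium-catalysed allylic substitution of 20 with KOSiEt3 ([Ir(cod)Cl]2, (Sa,Sc,Sc)-L, CH2Cl2, rt) should give triethyl{[(1S)-1-(2,2-dimethylchroman-6-yl)prop-2-enyl]oxy}silane F2. Bu4NF (THF, 0 °C) should release (1S)-1-(2,2-dimethylchroman-6-yl)prop-2-en-1-ol F3. ClCO2Me and pyridine (CH2Cl2, −20 °C, used without chromatography) should give (1S)-1-(2,2-dimethylchroman-6-yl)prop-2-enyl methyl carbonate F4. Rhodium-catalysed allylic etherification of F4 with lithium aryloxide 21 (RhCl(PPh3)3, P(OMe)3, THF, 0 °C → rt) proceeds with net retention through a configurationally stable enyl rhodium intermediate and is suited to ortho-disubstituted aryloxides. It should deliver 22.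

3. Step 13. While the second MOM group is being removed, the acid may add the 7-hydroxyl to the prenyl olefin (chroman formation) or hydrate that olefin. Reversible opening of ring C to the chalcone may erode C2. The fallback sets out from 24 and comes back at 27, and it separates the two unmasking events and replaces aqueous Brønsted acid in the acetal cleavage by thiol-assisted Lewis acid cleavage. Pyridinium p-toluenesulfonate in wet acetone (0 °C → rt) should hydrolyse only the enol ether and allow 25 to be isolated. ZnBr2 with n-PrSH (CH2Cl2, 0 °C, minutes) should then remove both MOM groups as the thioacetal and give 27 without prolonged exposure of the prenylated resorcinol to acid.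

**Further compounds**

F1 | step 12 | 6-[(1S)-1-[2-(1-methoxyethenyl)-3,5-bis(methoxymethoxy)-6-(3-methylbut-2-enyl)phenoxy]prop-2-enyl]-2,2-dimethylchroman | CC(C)=CCc1c(OCOC)cc(OCOC)c(C(=C)OC)c1O[C@H](c1ccc2c(c1)CCC(C)(C)O2)C=C
F2 | step 11 | triethyl{[(1S)-1-(2,2-dimethylchroman-6-yl)prop-2-enyl]oxy}silane | CC[Si](CC)(CC)O[C@H](c1ccc2c(c1)CCC(C)(C)O2)C=C
F3 | step 11 | (1S)-1-(2,2-dimethylchroman-6-yl)prop-2-en-1-ol | O[C@H](c1ccc2c(c1)CCC(C)(C)O2)C=C
F4 | step 11 | (1S)-1-(2,2-dimethylchroman-6-yl)prop-2-enyl methyl carbonate | COC(=O)O[C@H](c1ccc2c(c1)CCC(C)(C)O2)C=C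
F0 | step 13 | none | none
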